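## Retrosynthetic overview

1. The target is cut at the enamide C–N bond into a prochiral 2,6-dichloro-p-quinol acid and a primary dienamide. A desymmetrising amidation of one of the two mirror-image C–Cl bonds sets the ring stereocentre.
2. The quinol acid comes from a spiro ε-lactone by hydrolysis, and the lactone from a spiro[5.5]undecadiene-dione by Baeyer–Villiger ring expansion (C→O shift of the spiro carbon).
3. The spirodione comes from 2,6-dichloro-4-(1-hydroxycyclopentyl)phenol by oxidative dearomatisation with semipinacol ring expansion (cyclopentanol → cyclohexanone). The phenol comes from 4-bromophenol and cyclopentanone.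
4. The dienamide comes from an α-methyl aldehyde by HWE olefination. Its ester precursor comes from a stereoconvergent Ni-catalysed Negishi coupling of a chiral-pool alkylzinc with a racemic allylic chloride.
5. Ring order: the six-membered carbocycle is the starting arene. The cyclopentane is expanded to a spiro cyclohexanone, then to a seven-membered lactone, which is opened. No ring is built de novo.

Assumption: the sense of induction of the chiral ligand in step 6 is taken as written; if the first run shows the opposite sense, the mirror-image ligand is used. In step 8 the ligand enantiomer is chosen by trial.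

## Route

Step 1
Reactants: 1 4-bromophenol
Product: 2 4-bromo-2,6-dichlorophenol
Conditions: SO2Cl2 (2.1 equiv), i-Bu2NH (5 mol %), toluene, 70 °C
Reagents that add atoms: sulfuryl chloride, O=S(=O)(Cl)Cl
Why: Electrophilic aromatic chlorination; the para position is blocked by Br, so the amine-mediated chlorination goes to both ortho positions of the phenol.

Step 2
Reactants: 2 4-bromo-2,6-dichlorophenol; 3 cyclopentanone
Product: 5 2,6-dichloro-4-(1-hydroxycyclopentyl)phenol, via lithium 2,6-dichloro-4-lithiophenolate 4 (not isolated)
Conditions: n-BuLi (2.1 equiv), THF, −78 °C; then 3 (1.2 equiv), −78 → 0 °C; aq NH4Cl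
Reagents that add atoms: none
Why: O-deprotonation followed by bromine–lithium exchange (faster than Cl–Li exchange, and Li sits meta to both Cl so no aryne forms) gives an aryllithium that adds 1,2 to the ketone; the neutral work-up avoids dehydration of the benzylic tertiary alcohol.

Step 3
Reactants: 5 2,6-dichloro-4-(1-hydroxycyclopentyl)phenol
Product: 6 2,4-dichlorospiro[5.5]undeca-1,4-diene-3,7-dione
Conditions: PhI(OAc)2 (1.1 equiv), (CF3)2CHOH, 0 °C, 15 min
Reagents that add atoms: none
Why: Hypervalent-iodine oxidative dearomatisation makes the para carbon electron-deficient and a ring C–C bond of the adjacent carbinol migrates to it (semipinacol 1,2-shift), so the cyclopentanol expands to a spiro cyclohexanone and the phenol becomes the cross-conjugated dienone; the product is achiral.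

Step 4
Reactants: 6 2,4-dichlorospiro[5.5]undeca-1,4-diene-3,7-dione
Product: 8 5-(3,5-dichloro-1-hydroxy-4-oxocyclohexa-2,5-dien-1-yl)pentanoic acid, via spirolactone 7 (not isolated)
Conditions: mCPBA (1.5 equiv), NaHCO3, CH2Cl2, 0 °C → rt; aq NaHCO3 wash; then LiOH (2.2 equiv), THF/H2O, 0 °C, 30 min; 1 M HCl to pH 3
Reagents that add atoms: mCPBA, OOC(=O)c1cccc(Cl)c1; lithium hydroxide, [Li+].[OH-]
Why: Baeyer–Villiger ring expansion in which the quaternary, doubly allylic spiro carbon migrates to oxygen in preference to CH2 (the electron-poor chlorodienone is inert to peracid) gives the ε-lactone, and cold saponification unveils the tertiary carbinol and the carboxybutyl chain; 8 is achiral but prochiral at the carbinol carbon.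

Step 5
Reactants: 9 4-methylpent-3-en-2-ol (racemic)
Product: 10 rac-4-chloro-2-methylpent-2-ene
Conditions: conc. aq HCl, 0 °C, 30 min; dried over CaCl2, used cold without distillation
Reagents that add atoms: hydrogen chloride, Cl
Why: SN1 substitution through the 1,1,3-trimethylallyl cation; racemic material, and any tertiary allylic isomer present, is acceptable because the next step is stereoconvergent through a common allyl intermediate.

Step 6
Reactants: 11 methyl (R)-3-bromo-2-methylpropanoate; 10 rac-4-chloro-2-methylpent-2-ene
Product: 13 methyl (2S,4R)-2,4,6-trimethylhept-5-enoate, via alkylzinc bromide 12 (not isolated)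
Conditions: Zn dust (1.5 equiv), I2 (5 mol %), DMA, 70 °C; then 10 (1.0 equiv per 1.3 equiv 12), NiCl2·glyme (5 mol %), (S)-CH2CH2Ph-Pybox (5.5 mol %), NaCl, DMA/DMF, −10 °C, 24 h
Reagents that add atoms: none
Why: Stereoconvergent Ni/Pybox-catalysed asymmetric Negishi coupling of a racemic secondary allylic chloride: the C–C bond forms at the less hindered CH(Me) terminus of the allyl unit (the CMe2 end has no E/Z issue) and the catalyst sets C4 as R, while C2 is carried unchanged from 11 (its descriptor changes from R to S only because CH2Br outranks CO2Me and CH2R does not).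

Step 7
Reactants: 13 methyl (2S,4R)-2,4,6-trimethylhept-5-enoate
Product: 15 (2E,4S,6R)-4,6,8-trimethylnona-2,7-dienamide, via aldehyde 14 (not isolated)
Conditions: DIBAL-H (1.05 equiv), CH2Cl2, −78 °C, 1 h; then (EtO)2P(O)CH2CONH2/NaH (1.3 equiv) in THF, −78 °C → rt; aq Rochelle salt
Reagents that add atoms: diethyl (2-amino-2-oxoethyl)phosphonate, CCOP(=O)(OCC)CC(N)=O
Why: Partial reduction stops at the aluminium hemiacetal, which releases aldehyde 14 only as it is consumed so the α-centre does not epimerise, and the Horner–Wadsworth–Emmons reaction of the stabilised phosphonate gives the (E)-enamide.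

Step 8
Reactants: 8 5-(3,5-dichloro-1-hydroxy-4-oxocyclohexa-2,5-dien-1-yl)pentanoic acid; 15 (2E,4S,6R)-4,6,8-trimethylnona-2,7-dienamide
Product: 16 5-[(1R)-3-chloro-1-hydroxy-4-oxo-5-{[(2E,4S,6R)-4,6,8-trimethylnona-2,7-dienoyl]amino}cyclohexa-2,5-dien-1-yl]pentanoic acid (CNP0128873.1)
Conditions: Pd2(dba)3 (2.5 mol %), DTBM-SEGPHOS (6 mol %, whichever enantiomer gives the 1R ring centre), Cs2CO3 (2.5 equiv), 15 (1.0 equiv), t-AmOH, 50 °C; then 0.5 M HCl to pH 3–4, 0 °C
Reagents that add atoms: none
Why: Proposed new method: an enantiotopic-group-selective Pd-catalysed amidation of one of the two vinyl C–Cl bonds of the prochiral dichloroquinol, in which the chiral bisphosphine–Pd(0) binds one of the two mirror-image enone arms (the caesium alkoxide and carboxylate on the carbinol carbon mark one face), inserts irreversibly into that C–Cl bond, and amidate binding and C–N reductive elimination give the enamide and set the ring centre as R; the enamide product is more electron-rich so the second C–Cl reacts more slowly and any over-reaction removes mainly the minor epimer, and the side-chain stereocentres are too far from nitrogen to interfere; the closest known reaction types are Buchwald–Hartwig amidation of aryl and vinyl chlorides, Pd-catalysed desymmetrising C–N coupling of substrates with two enantiotopic aryl halides, and Rh- or Cu-catalysed desymmetrisation of 4,4-disubstituted cyclohexadienones.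

## Compound list

1 | 4-bromophenol | Oc1ccc(Br)cc1 | starting material
2 | 4-bromo-2,6-dichlorophenol | Oc1c(Cl)cc(Br)cc1Cl | intermediate
3 | cyclopentanone | O=C1CCCC1 | starting material
4 | lithium 2,6-dichloro-4-lithiophenolate | [Li]Oc1c(Cl)cc([Li])cc1Cl | intermediate
5 | 2,6-dichloro-4-(1-hydroxycyclopentyl)phenol | Oc1c(Cl)cc(cc1Cl)C1(O)CCCC1 | intermediate
6 | 2,4-dichlorospiro[5.5]undeca-1,4-diene-3,7-dione | O=C1C(Cl)=CC2(CCCCC2=O)C=C1Cl | intermediate
7 | 2,4-dichloro-7-oxaspiro[5.6]dodeca-1,4-diene-3,8-dione (spirolactone) | O=C1C(Cl)=CC2(CCCCC(=O)O2)C=C1Cl | intermediate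
8 | 5-(3,5-dichloro-1-hydroxy-4-oxocyclohexa-2,5-dien-1-yl)pentanoic acid | OC(=O)CCCCC1(O)C=C(Cl)C(=O)C(Cl)=C1 | intermediate
9 | 4-methylpent-3-en-2-ol (racemic) | CC(C)=CC(C)O | starting material
10 | rac-4-chloro-2-methylpent-2-ene (may contain its allylic isomer 4-chloro-4-methylpent-2-ene) | CC(C)=CC(C)Cl | intermediate
11 | methyl (R)-3-bromo-2-methylpropanoate | COC(=O)[C@@H](C)CBr | starting material
12 | [(R)-3-methoxy-2-methyl-3-oxopropyl]zinc bromide (alkylzinc bromide) | COC(=O)[C@@H](C)C[Zn]Br | intermediate
13 | methyl (2S,4R)-2,4,6-trimethylhept-5-enoate | CC(C)=C[C@H](C)C[C@H](C)C(=O)OC | intermediate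
14 | (2S,4R)-2,4,6-trimethylhept-5-enal (aldehyde) | CC(C)=C[C@H](C)C[C@H](C)C=O | intermediate
15 | (2E,4S,6R)-4,6,8-trimethylnona-2,7-dienamide | CC(C)=C[C@H](C)C[C@H](C)/C=C/C(N)=O | intermediate
16 | 5-[(1R)-3-chloro-1-hydroxy-4-oxo-5-{[(2E,4S,6R)-4,6,8-trimethylnona-2,7-dienoyl]amino}cyclohexa-2,5-dien-1-yl]pentanoic acid | CC(C)=C[C@H](C)C[C@H](C)/C=C/C(=O)NC1=C[C@](O)(CCCCC(=O)O)C=C(Cl)C1=O | target

## Step count and risk

Total steps: 8. Longest linear sequence: 5 (steps 1, 2, 3, 4, 8). The side chain takes 3 steps (5, 6, 7).

The three steps most likely to fail: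

Step 8 (the proposed new method). The enantiotopic C–Cl discrimination may be low, or the free quinol acid may not tolerate the conditions. The fallback uses known chemistry and sets out from 8 and 15. The coupling is run with an achiral catalyst for amidation of activated chlorides (tBuBrettPhos-Pd G3, Cs2CO3, t-AmOH, 60 °C). This gives a roughly 1:1 mixture of 16 and the (1S)-ring epimer of 16 F1. The two are diastereomers and are separated by preparative HPLC on a chiral stationary phase, which brings the route back at 16.

Step 4 (Baeyer–Villiger). The CH2 group may migrate instead of the spiro carbon, or acid may trigger a dienone–phenol acyl shift in 6. The fallback sets out from 2 and avoids 5, 6 and 7. A Heck reaction of 2 with pent-4-enoic acid (Pd(OAc)2, P(o-tol)3, K2CO3, DMF, 100 °C) gives (E)-5-(3,5-dichloro-4-hydroxyphenyl)pent-4-enoic acid F2. Hydrogenation of the alkene with H2 and RhCl(PPh3)3, which leaves the aryl chlorides intact, gives 5-(3,5-dichloro-4-hydroxyphenyl)pentanoic acid F3. Hydroxylative dearomatisation with PhI(OAc)2 in MeCN/H2O at 0 °C, with water adding at the para carbon, returns to the route at 8. This bypass also covers a failure of the oxidative ring expansion in step 3.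

Step 6 (asymmetric Negishi coupling). The 1,1,3-trimethylallyl electrophile is outside the usual substrate range, so regioselectivity or selectivity at C4 may be poor. The fallback sets out from 11 through the same zinc reagent 12. It is coupled under the same Ni/Pybox conditions with the standard symmetrical electrophile, racemic (E)-4-chloropent-2-ene, which removes the regiochemical question. This gives methyl (2S,4R,5E)-2,4-dimethylhept-5-enoate F4. Cross-metathesis of F4 with neat 2-methylbut-2-ene (Grubbs second-generation catalyst, 40 °C) then installs the isopropylidene end and returns to the route at 13.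

## Further compounds

F1 | step 8 | 5-[(1S)-3-chloro-1-hydroxy-4-oxo-5-{[(2E,4S,6R)-4,6,8-trimethylnona-2,7-dienoyl]amino}cyclohexa-2,5-dien-1-yl]pentanoic acid | CC(C)=C[C@H](C)C[C@H](C)/C=C/C(=O)NC1=C[C@@](O)(CCCCC(=O)O)C=C(Cl)C1=O
F2 | step 4 | (E)-5-(3,5-dichloro-4-hydroxyphenyl)pent-4-enoic acid | OC(=O)CC/C=C/c1cc(Cl)c(O)c(Cl)c1
F3 | step 4 | 5-(3,5-dichloro-4-hydroxyphenyl)pentanoic acid | OC(=O)CCCCc1cc(Cl)c(O)c(Cl)c1
F4 | step 6 | methyl (2S,4R,5E)-2,4-dimethylhept-5-enoate | C/C=C/[C@H](C)C[C@H](C)C(=O)OC
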